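**Retrosynthetic overview**

1. Numbering follows the 1H-indene core of the target: C1 (CHMe), C2=C3(Me), C3a, C4 (Me, CO2H), C5 (Et, phenylbutadienyl), C6=C7(Me), C7a.
2. Target 23 ⇐ aldehyde 21 (Pinnick oxidation) ⇐ acyclic (2E,4Z)-hexaenal 20 by an intramolecular Diels–Alder reaction that forms the ring-fusion bond C3a–C7a together with C4–C5, so the five- and the six-membered ring close in the same step.
3. Enabling feature: the six-membered ring C3a–C4–C5–C6=C7–C7a is a cyclohexene with its C6=C7 bond opposite the C3a–C4 bond and a carbonyl group on C4 (Diels–Alder retron); the cis C2=C3 alkene of the five-membered ring is a rigid three-atom tether (C1–C2=C3) between diene terminus C7a and dienophile carbon C3a.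
4. 20 ⇐ dienol 19, built outward from the single stereocentre C1 (from methyl (R)-3-hydroxy-2-methylpropanoate): diene arm by two Wittig reactions and one Horner–Wadsworth–Emmons reaction, dienophile arm by a Still–Gennari and a Wittig reaction; C3a, C4, C5 and C7a are all induced by C1 and the alkene geometries.

Key step: step 13

Assumption: the stabilised ylides 5, 7 and 17 and the phosphonates 9 and 13 are treated as purchasable reagents, and all polyene intermediates are handled with exclusion of light.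

**Route**

Step 1
Reactants: 1 methyl (R)-3-hydroxy-2-methylpropanoate; 2 tert-butyl(chloro)dimethylsilane
Product: 3 methyl (R)-3-[(tert-butyldimethylsilyl)oxy]-2-methylpropanoate
Conditions: imidazole, DMF, 0 °C to rt
Reagents that add atoms: tert-butyl(chloro)dimethylsilane (2), C[Si](C)(Cl)C(C)(C)C
Why: Imidazole-assisted silylation masks the primary alcohol (the later C2 terminus) and does not touch the stereocentre.

Step 2
Reactants: 3 methyl (R)-3-[(tert-butyldimethylsilyl)oxy]-2-methylpropanoate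
Product: 4 (R)-3-[(tert-butyldimethylsilyl)oxy]-2-methylpropanal
Conditions: i-Bu2AlH (1.05 equiv), CH2Cl2, −78 °C; aq. potassium sodium tartrate
Reagents that add atoms: none
Why: Partial ester reduction stops at the aluminium hemiacetal at −78 °C and releases the aldehyde on work-up under non-basic conditions, so the α-stereocentre should be kept.

Step 3
Reactants: 4 (R)-3-[(tert-butyldimethylsilyl)oxy]-2-methylpropanal; 5 2-(triphenylphosphoranylidene)propanal
Product: 6 (2E,4S)-5-[(tert-butyldimethylsilyl)oxy]-2,4-dimethylpent-2-enal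
Conditions: PhMe, 80 °C
Reagents that add atoms: 2-(triphenylphosphoranylidene)propanal (5), CC(C=O)=P(c1ccccc1)(c1ccccc1)c1ccccc1
Why: Wittig reaction with a stabilised formyl ylide is E-selective and gives the trisubstituted enal (later C7=C7a) in one two-carbon homologation without redox steps.

Step 4
Reactants: 6 (2E,4S)-5-[(tert-butyldimethylsilyl)oxy]-2,4-dimethylpent-2-enal; 7 2-(triphenylphosphoranylidene)butanal
Product: 8 (2E,4E,6S)-7-[(tert-butyldimethylsilyl)oxy]-2-ethyl-4,6-dimethylhepta-2,4-dienal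
Conditions: PhMe, 110 °C
Reagents that add atoms: 2-(triphenylphosphoranylidene)butanal (7), CCC(C=O)=P(c1ccccc1)(c1ccccc1)c1ccccc1
Why: A second E-selective stabilised-ylide Wittig reaction places the formyl carbon trans and the ethyl group cis to the chain, which is the diene geometry (later C5=C6) that the cycloaddition needs.

Step 5
Reactants: 8 (2E,4E,6S)-7-[(tert-butyldimethylsilyl)oxy]-2-ethyl-4,6-dimethylhepta-2,4-dienal; 9 diethyl [(2E)-3-phenylprop-2-en-1-yl]phosphonate
Product: 10 tert-butyl{[(2S,3E,5E,7E,9E)-6-ethyl-2,4-dimethyl-10-phenyldeca-3,5,7,9-tetraen-1-yl]oxy}dimethylsilane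
Conditions: NaN(SiMe3)2, THF, −78 °C to 0 °C
Reagents that add atoms: diethyl [(2E)-3-phenylprop-2-en-1-yl]phosphonate (9), CCOP(=O)(C/C=C/c1ccccc1)OCC
Why: Horner–Wadsworth–Emmons olefination with the allylic phosphonate anion forms the new disubstituted alkene with E geometry and completes the (1E,3E)-4-phenylbutadienyl unit.

Step 6
Reactants: 10 tert-butyl{[(2S,3E,5E,7E,9E)-6-ethyl-2,4-dimethyl-10-phenyldeca-3,5,7,9-tetraen-1-yl]oxy}dimethylsilane
Product: 11 (2S,3E,5E,7E,9E)-6-ethyl-2,4-dimethyl-10-phenyldeca-3,5,7,9-tetraen-1-ol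
Conditions: HF·pyridine, pyridine, THF, 0 °C to rt
Reagents that add atoms: none
Why: Pyridine-buffered fluoride cleavage of the primary silyl ether should leave the tetraene untouched.

Step 7
Reactants: 11 (2S,3E,5E,7E,9E)-6-ethyl-2,4-dimethyl-10-phenyldeca-3,5,7,9-tetraen-1-ol
Product: 12 (2S,3E,5E,7E,9E)-6-ethyl-2,4-dimethyl-10-phenyldeca-3,5,7,9-tetraenal
Conditions: Dess–Martin periodinane, pyridine, CH2Cl2, 0 °C; used crude at once
Reagents that add atoms: none
Why: Dess–Martin oxidation works under buffered, non-enolising conditions, so the α-stereocentre and the β,γ-position of the alkene should survive if the aldehyde is used immediately.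

Step 8
Reactants: 12 (2S,3E,5E,7E,9E)-6-ethyl-2,4-dimethyl-10-phenyldeca-3,5,7,9-tetraenal; 13 ethyl 2-[bis(2,2,2-trifluoroethoxy)phosphoryl]propanoate
Product: 14 ethyl (2Z,4S,5E,7E,9E,11E)-8-ethyl-2,4,6-trimethyl-12-phenyldodeca-2,5,7,9,11-pentaenoate
Conditions: KN(SiMe3)2, 18-crown-6, THF, −78 °C
Reagents that add atoms: ethyl 2-[bis(2,2,2-trifluoroethoxy)phosphoryl]propanoate (13), CCOC(=O)C(C)P(=O)(OCC(F)(F)F)OCC(F)(F)F
Why: Still–Gennari olefination (irreversible addition and fast elimination of the electron-poor phosphonate at −78 °C) gives the (Z)-trisubstituted enoate, the later cis C2=C3 alkene, while the low temperature disfavours α-epimerisation.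

Step 9
Reactants: 14 ethyl (2Z,4S,5E,7E,9E,11E)-8-ethyl-2,4,6-trimethyl-12-phenyldodeca-2,5,7,9,11-pentaenoate
Product: 15 (2Z,4S,5E,7E,9E,11E)-8-ethyl-2,4,6-trimethyl-12-phenyldodeca-2,5,7,9,11-pentaen-1-ol
Conditions: i-Bu2AlH (2.5 equiv), CH2Cl2, −78 °C
Reagents that add atoms: none
Why: 1,2-Reduction of the enoate by i-Bu2AlH gives the allylic alcohol without changing alkene geometry.

Step 10
Reactants: 15 (2Z,4S,5E,7E,9E,11E)-8-ethyl-2,4,6-trimethyl-12-phenyldodeca-2,5,7,9,11-pentaen-1-ol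
Product: 16 (2Z,4S,5E,7E,9E,11E)-8-ethyl-2,4,6-trimethyl-12-phenyldodeca-2,5,7,9,11-pentaenal
Conditions: MnO2, CH2Cl2, rt
Reagents that add atoms: none
Why: MnO2 oxidises the allylic alcohol selectively under neutral conditions, which should preserve the Z geometry of the enal.

Step 11
Reactants: 16 (2Z,4S,5E,7E,9E,11E)-8-ethyl-2,4,6-trimethyl-12-phenyldodeca-2,5,7,9,11-pentaenal; 17 ethyl 2-(triphenylphosphoranylidene)propanoate
Product: 18 ethyl (2E,4Z,6S,7E,9E,11E,13E)-10-ethyl-2,4,6,8-tetramethyl-14-phenyltetradeca-2,4,7,9,11,13-hexaenoate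
Conditions: CH2Cl2, rt
Reagents that add atoms: ethyl 2-(triphenylphosphoranylidene)propanoate (17), CCOC(=O)C(C)=P(c1ccccc1)(c1ccccc1)c1ccccc1
Why: Wittig reaction with the stabilised ylide at ambient temperature gives the (E)-α-methyl enoate, the dienophile geometry that later translates into the cis relation of H3a and the carboxyl group.

Step 12
Reactants: 18 ethyl (2E,4Z,6S,7E,9E,11E,13E)-10-ethyl-2,4,6,8-tetramethyl-14-phenyltetradeca-2,4,7,9,11,13-hexaenoate
Product: 19 (2E,4Z,6S,7E,9E,11E,13E)-10-ethyl-2,4,6,8-tetramethyl-14-phenyltetradeca-2,4,7,9,11,13-hexaen-1-ol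
Conditions: i-Bu2AlH (2.5 equiv), CH2Cl2, −78 °C
Reagents that add atoms: none
Why: i-Bu2AlH reduction of the dienoate to the dienol prepares the oxidation-triggered cycloaddition and keeps the polyene below the temperature at which it could cyclise as the ester.

Step 13
Reactants: 19 (2E,4Z,6S,7E,9E,11E,13E)-10-ethyl-2,4,6,8-tetramethyl-14-phenyltetradeca-2,4,7,9,11,13-hexaen-1-ol
Product: 21 (1R,3aR,4R,5S,7aS)-5-ethyl-1,3,4,7-tetramethyl-5-[(1E,3E)-4-phenylbuta-1,3-dien-1-yl]-3a,4,5,7a-tetrahydro-1H-indene-4-carbaldehyde, via hexaenal 20 (not isolated)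
Conditions: MnO2, CH2Cl2, rt; filter; then PhMe (0.005 M), BHT, 70 °C
Reagents that add atoms: none
Why: MnO2 oxidises the allylic alcohol to (2E,4Z)-dienal 20, whose α-methyl enal then adds as dienophile to the 1,1,3,4-tetrasubstituted diene in a thermal, asynchronous concerted [4+2] cycloaddition in which the C7a–C3a bond (nucleophilic diene terminus to enal β-carbon) runs ahead of the congested C5–C4 bond; the closest known reaction type is the oxidation-triggered intramolecular Diels–Alder reaction of 1,3,8-nonatrienes to hydrindenes. The cyclohexene closes as the cycloadduct ring, and the cyclopentene closes in the fused (type 1) mode across the three-atom tether, whose cis C2=C3 alkene holds diene terminus and dienophile within bonding distance. C7a is set by the C1 stereocentre: 1,3-allylic strain with the C7 methyl group keeps H1 in the diene plane, so the tether delivers the dienophile to the face anti to the C1 methyl group. C3a and C4 are set by the (E)-dienophile geometry and C5 by the (E)-diene geometry (dienyl group outside, ethyl group inside), both transferred suprafacially; their relation to C7a comes from the endo orientation of the formyl group, which places the tether exo and should give the trans ring fusion with CHO cis to the dienyl group. The step needs endo over exo and anti over syn facial selectivity and must be faster than a [1,5]-hydrogen shift in the (Z)-dienal; the aldehyde oxidation level (strong activation, secondary orbital overlap, reaction at 70 °C or below), the single allylic stereocentre and high dilution are chosen to secure this.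

Step 14
Reactants: 21 (1R,3aR,4R,5S,7aS)-5-ethyl-1,3,4,7-tetramethyl-5-[(1E,3E)-4-phenylbuta-1,3-dien-1-yl]-3a,4,5,7a-tetrahydro-1H-indene-4-carbaldehyde; 22 sodium chlorite
Product: 23 (1R,3aR,4R,5S,7aS)-5-ethyl-1,3,4,7-tetramethyl-5-[(1E,3E)-4-phenylbuta-1,3-dien-1-yl]-3a,4,5,7a-tetrahydro-1H-indene-4-carboxylic acid
Conditions: NaClO2, NaH2PO4, 2-methyl-2-butene, t-BuOH/THF/H2O, 0 °C to rt
Reagents that add atoms: sodium chlorite (22), [Na+].[O-]Cl=O
Why: Pinnick oxidation converts the neopentyl aldehyde, which has no α-hydrogen and cannot epimerise, into the acid, while 2-methyl-2-butene traps hypochlorous acid before it can attack the diene side chain.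

**Compound list**

1 | methyl (R)-3-hydroxy-2-methylpropanoate | COC(=O)[C@H](C)CO | starting material
2 | tert-butyl(chloro)dimethylsilane | C[Si](C)(Cl)C(C)(C)C | starting material
3 | methyl (R)-3-[(tert-butyldimethylsilyl)oxy]-2-methylpropanoate | COC(=O)[C@H](C)CO[Si](C)(C)C(C)(C)C | intermediate
4 | (R)-3-[(tert-butyldimethylsilyl)oxy]-2-methylpropanal | O=C[C@H](C)CO[Si](C)(C)C(C)(C)C | intermediate
5 | 2-(triphenylphosphoranylidene)propanal | CC(C=O)=P(c1ccccc1)(c1ccccc1)c1ccccc1 | starting material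
6 | (2E,4S)-5-[(tert-butyldimethylsilyl)oxy]-2,4-dimethylpent-2-enal | O=C/C(C)=C/[C@H](C)CO[Si](C)(C)C(C)(C)C | intermediate
7 | 2-(triphenylphosphoranylidene)butanal | CCC(C=O)=P(c1ccccc1)(c1ccccc1)c1ccccc1 | starting material
8 | (2E,4E,6S)-7-[(tert-butyldimethylsilyl)oxy]-2-ethyl-4,6-dimethylhepta-2,4-dienal | O=C/C(CC)=C/C(C)=C/[C@H](C)CO[Si](C)(C)C(C)(C)C | intermediate
9 | diethyl [(2E)-3-phenylprop-2-en-1-yl]phosphonate | CCOP(=O)(C/C=C/c1ccccc1)OCC | starting material
10 | tert-butyl{[(2S,3E,5E,7E,9E)-6-ethyl-2,4-dimethyl-10-phenyldeca-3,5,7,9-tetraen-1-yl]oxy}dimethylsilane | CC/C(/C=C/C=C/c1ccccc1)=C\C(C)=C\[C@H](C)CO[Si](C)(C)C(C)(C)C | intermediate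
11 | (2S,3E,5E,7E,9E)-6-ethyl-2,4-dimethyl-10-phenyldeca-3,5,7,9-tetraen-1-ol | CC/C(/C=C/C=C/c1ccccc1)=C\C(C)=C\[C@H](C)CO | intermediate
12 | (2S,3E,5E,7E,9E)-6-ethyl-2,4-dimethyl-10-phenyldeca-3,5,7,9-tetraenal | CC/C(/C=C/C=C/c1ccccc1)=C\C(C)=C\[C@H](C)C=O | intermediate
13 | ethyl 2-[bis(2,2,2-trifluoroethoxy)phosphoryl]propanoate | CCOC(=O)C(C)P(=O)(OCC(F)(F)F)OCC(F)(F)F | starting material
14 | ethyl (2Z,4S,5E,7E,9E,11E)-8-ethyl-2,4,6-trimethyl-12-phenyldodeca-2,5,7,9,11-pentaenoate | CC/C(/C=C/C=C/c1ccccc1)=C\C(C)=C\[C@H](C)/C=C(C)\C(=O)OCC | intermediate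
15 | (2Z,4S,5E,7E,9E,11E)-8-ethyl-2,4,6-trimethyl-12-phenyldodeca-2,5,7,9,11-pentaen-1-ol | CC/C(/C=C/C=C/c1ccccc1)=C\C(C)=C\[C@H](C)/C=C(C)\CO | intermediate
16 | (2Z,4S,5E,7E,9E,11E)-8-ethyl-2,4,6-trimethyl-12-phenyldodeca-2,5,7,9,11-pentaenal | CC/C(/C=C/C=C/c1ccccc1)=C\C(C)=C\[C@H](C)/C=C(C)\C=O | intermediate
17 | ethyl 2-(triphenylphosphoranylidene)propanoate | CCOC(=O)C(C)=P(c1ccccc1)(c1ccccc1)c1ccccc1 | starting material
18 | ethyl (2E,4Z,6S,7E,9E,11E,13E)-10-ethyl-2,4,6,8-tetramethyl-14-phenyltetradeca-2,4,7,9,11,13-hexaenoate | CC/C(/C=C/C=C/c1ccccc1)=C\C(C)=C\[C@H](C)/C=C(C)\C=C(C)\C(=O)OCC | intermediate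
19 | (2E,4Z,6S,7E,9E,11E,13E)-10-ethyl-2,4,6,8-tetramethyl-14-phenyltetradeca-2,4,7,9,11,13-hexaen-1-ol | CC/C(/C=C/C=C/c1ccccc1)=C\C(C)=C\[C@H](C)/C=C(C)\C=C(C)\CO | intermediate
20 | (2E,4Z,6S,7E,9E,11E,13E)-10-ethyl-2,4,6,8-tetramethyl-14-phenyltetradeca-2,4,7,9,11,13-hexaenal | CC/C(/C=C/C=C/c1ccccc1)=C\C(C)=C\[C@H](C)/C=C(C)\C=C(C)\C=O | intermediate (not isolated)
21 | (1R,3aR,4R,5S,7aS)-5-ethyl-1,3,4,7-tetramethyl-5-[(1E,3E)-4-phenylbuta-1,3-dien-1-yl]-3a,4,5,7a-tetrahydro-1H-indene-4-carbaldehyde | CC[C@]1(/C=C/C=C/c2ccccc2)C=C(C)[C@H]2[C@H](C)C=C(C)[C@@H]2[C@@]1(C)C=O | intermediate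
22 | sodium chlorite | [Na+].[O-]Cl=O | starting material
23 | (1R,3aR,4R,5S,7aS)-5-ethyl-1,3,4,7-tetramethyl-5-[(1E,3E)-4-phenylbuta-1,3-dien-1-yl]-3a,4,5,7a-tetrahydro-1H-indene-4-carboxylic acid | CC[C@]1(/C=C/C=C/c2ccccc2)C=C(C)[C@H]2[C@H](C)C=C(C)[C@@H]2[C@@]1(C)C(=O)O | target

**Step count and risks**

Total step count: 14. Longest linear sequence: 14 steps (from 1).

Three steps most likely to fail:

1. Step 13. What may go wrong: erosion of endo selectivity (cis-fused cycloadduct), or a suprafacial [1,5]-hydrogen shift in the (Z)-dienal that outruns closure of the congested C4–C5 bond. The fallback sets out from ester 18 and comes back to the route at 21. The cycloaddition is moved to the ester oxidation level and run as a Lewis-acid-promoted reaction: EtAlCl2 (1.1 equiv) in CH2Cl2 at −40 to 0 °C should give, through the tighter and more endo-selective aluminium-complexed transition state and well below the temperature of the hydrogen shift, ethyl (1R,3aR,4R,5S,7aS)-5-ethyl-1,3,4,7-tetramethyl-5-[(1E,3E)-4-phenylbuta-1,3-dien-1-yl]-3a,4,5,7a-tetrahydro-1H-indene-4-carboxylate F1. LiAlH4 in Et2O at 0 °C then reduces the hindered ester to [(1R,3aR,4R,5S,7aS)-5-ethyl-1,3,4,7-tetramethyl-5-[(1E,3E)-4-phenylbuta-1,3-dien-1-yl]-3a,4,5,7a-tetrahydro-1H-inden-4-yl]methanol F2, and Dess–Martin oxidation returns aldehyde 21.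

2. Step 8. What may go wrong: enolisation of the doubly activated aldehyde 12 (formed in step 7) under the basic olefination conditions, which epimerises the only stereocentre or moves the β,γ-alkene into conjugation. The fallback sets out from alcohol 11 and comes back at 15; it reverses the polarity of the olefination so that no aldehyde is ever placed next to the stereocentre. Iodination (I2, PPh3, imidazole, CH2Cl2, 0 °C) gives [(1E,3E,5E,7E,9S)-5-ethyl-10-iodo-7,9-dimethyldeca-1,3,5,7-tetraen-1-yl]benzene F3, and PPh3 in MeCN at 70 °C gives [(2S,3E,5E,7E,9E)-6-ethyl-2,4-dimethyl-10-phenyldeca-3,5,7,9-tetraen-1-yl]triphenylphosphonium iodide F4. Its non-stabilised ylide (NaN(SiMe3)2, THF, −78 °C) is combined with 1-[(tert-butyldimethylsilyl)oxy]propan-2-one in a Z-selective Wittig reaction of an α-silyloxy ketone to give tert-butyl{[(2Z,4S,5E,7E,9E,11E)-8-ethyl-2,4,6-trimethyl-12-phenyldodeca-2,5,7,9,11-pentaen-1-yl]oxy}dimethylsilane F5. HF·pyridine then releases allylic alcohol 15.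

3. Step 4. What may go wrong: slow addition of the hindered, weakly nucleophilic α-ethyl formyl ylide to the α-methyl enal, so that prolonged heating leads to decomposition and loss of geometric purity. The fallback sets out from enal 6 and comes back at 8. A Horner–Wadsworth–Emmons reaction with triethyl 2-phosphonobutanoate (NaH, THF, 0 °C to rt) gives ethyl (2E,4E,6S)-7-[(tert-butyldimethylsilyl)oxy]-2-ethyl-4,6-dimethylhepta-2,4-dienoate F6. i-Bu2AlH (CH2Cl2, −78 °C) gives (2E,4E,6S)-7-[(tert-butyldimethylsilyl)oxy]-2-ethyl-4,6-dimethylhepta-2,4-dien-1-ol F7, and MnO2 (CH2Cl2, rt) returns dienal 8.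

**Further compounds**

F1 | step 13 | ethyl (1R,3aR,4R,5S,7aS)-5-ethyl-1,3,4,7-tetramethyl-5-[(1E,3E)-4-phenylbuta-1,3-dien-1-yl]-3a,4,5,7a-tetrahydro-1H-indene-4-carboxylate | CC[C@]1(/C=C/C=C/c2ccccc2)C=C(C)[C@H]2[C@H](C)C=C(C)[C@@H]2[C@@]1(C)C(=O)OCC
F2 | step 13 | [(1R,3aR,4R,5S,7aS)-5-ethyl-1,3,4,7-tetramethyl-5-[(1E,3E)-4-phenylbuta-1,3-dien-1-yl]-3a,4,5,7a-tetrahydro-1H-inden-4-yl]methanol | CC[C@]1(/C=C/C=C/c2ccccc2)C=C(C)[C@H]2[C@H](C)C=C(C)[C@@H]2[C@@]1(C)CO
F3 | step 8 | [(1E,3E,5E,7E,9S)-5-ethyl-10-iodo-7,9-dimethyldeca-1,3,5,7-tetraen-1-yl]benzene | CC/C(/C=C/C=C/c1ccccc1)=C\C(C)=C\[C@H](C)CI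
F4 | step 8 | [(2S,3E,5E,7E,9E)-6-ethyl-2,4-dimethyl-10-phenyldeca-3,5,7,9-tetraen-1-yl]triphenylphosphonium iodide | CC/C(/C=C/C=C/c1ccccc1)=C\C(C)=C\[C@H](C)C[P+](c1ccccc1)(c1ccccc1)c1ccccc1.[I-]
F5 | step 8 | tert-butyl{[(2Z,4S,5E,7E,9E,11E)-8-ethyl-2,4,6-trimethyl-12-phenyldodeca-2,5,7,9,11-pentaen-1-yl]oxy}dimethylsilane | CC/C(/C=C/C=C/c1ccccc1)=C\C(C)=C\[C@H](C)/C=C(C)\CO[Si](C)(C)C(C)(C)C
F6 | step 4 | ethyl (2E,4E,6S)-7-[(tert-butyldimethylsilyl)oxy]-2-ethyl-4,6-dimethylhepta-2,4-dienoate | CCOC(=O)/C(CC)=C/C(C)=C/[C@H](C)CO[Si](C)(C)C(C)(C)C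
F7 | step 4 | (2E,4E,6S)-7-[(tert-butyldimethylsilyl)oxy]-2-ethyl-4,6-dimethylhepta-2,4-dien-1-ol | OC/C(CC)=C/C(C)=C/[C@H](C)CO[Si](C)(C)C(C)(C)C
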